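Start from 0.989, the ratio of target to other capture product at the first reading of Tuesday's run, and divide the charges out of it to get a number that travels to other flasks.

| flask | starting material | first nucleophile | second nucleophile | remark | time |
|---|---|---|---|---|---|
| Tuesday's | 0.050 M | 0.50 M | 0.13 M | run made earlier |  |
| Monday's | 0.20 M | 0.50 M | 0.13 M | run made earlier |  |
| flask | 0.10 M | 0.500 M | 0.130 M |  | 10 min |

| run | time / min | target / % | other capture product / % |
|---|---|---|---|
| Tuesday's | 3.00 | 25.9 | 26.2 |
| Tuesday's | 6.00 | 35.9 | 37.7 |
| Tuesday's | 10.0 | 40.6 | 48.0 |
| Tuesday's | 12.0 | 42.4 | 49.9 |
| Monday's | 1.00 | 9.2 | 9.3 |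
| Monday's | 2.00 | 18.2 | 16.5 |
| Monday's | 5.00 | 34.3 | 31.0 |
| Monday's | 12.0 | 47.5 | 42.0 |

(readings scatter by 1 percentage point)

- ratio of target to other capture product at 6.0 s
- ratio of target to other capture product at 1.0 min
- ratio of target to other capture product at 10 min

Treat the intermediate as short-lived and in a steady state, so that the first nucleophile, F, and the second, S, compete for one pool. Its concentration then cancels from the ratio of the two capture rates, however fast the starting material feeds it:

d[target]/d[other capture product] = s·[F]/[S]

Take s from Tuesday's first reading and the charges, remembering that each reading is good to 1 percentage point: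

s = 0.257

This s is the selectivity factor, the capture constant of F over that of S.

Now build the flask. With the main step alone, both nucleophiles stay at their charges and the ratio is

s·[F]₀/[S]₀ = 0.989

Commit to this at 6.0 s and 1.0 min.

Add the use of S by capture. Monday's run spends 64.6% of its S by its last reading, far more than Tuesday's 19.2%, and its ratio rises to 1.13.

Add the self-condensation of F. Tuesday's ratio sinks to 0.850 although capture has used 4.24% of its F, less than the share of its S, so F must be falling by another route.

The new flask's charge of starting material lies between the two runs' charges, so commit at 10 min to a bracket and not to a single number: between Tuesday's reading of 0.846 at 10.0 min and Monday's 1.13, which was read later, at 12.0 min.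

The forecast, reading that “The two runs drift in opposite directions”, gives 1.1, 1.07 and 0.96, starting higher than my reckoning.

The flask gives 1.01 at 6.0 s, 1.00 at 1.0 min and 0.947 at 10 min, when 51.8% of F and 65.1% of S remain of their charges. Put these into the rule: new target is then forming at 0.786 per other capture product, below the accumulated ratio.

    intermediate → side product (k = 0.0160 /s)
    first nucleophile + intermediate → target (k = 2.20 /M/s)
    2 first nucleophile → self-condensation product (k = 0.00130 /M/s)
    starting material ⇌ intermediate (K = 0.0320, k = 0.00400 /s)
    second nucleophile + intermediate → other capture product (k = 8.40 /M/s)

Carry s to the neighbour flask charged with 2.0 M of F: it gives 3.95 at the start. The computed ratio is 3.97 at 6.0 s, and it comes down to 2.30 at 10 min, with 23.5% of F remaining.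

(The earlier runs and the new flask come from a simulation with constants of no real substance; noise was put on by code.)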